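**Retrosynthetic overview**
- Target ⇐ desilylation ⇐ hydroxymethyl Stille coupling (C8–C17, Bu3SnCH2OH as hydroxymethyl anion) on the Δ7 enol triflate of an 8-oxo-17-nor-ent-labdenyl ester ⇐ esterification of the bicyclic keto alcohol with TBS-protected 32-hydroxydotriacontanoic acid (C11 + C10 + C11 by two copper-catalysed Grignard couplings).
- Bicyclic ketone ⇐ one enantioselective proton-initiated cation–olefin cascade of an acyclic (Z)-enol acetate: ring A closes first (C4–C5), then ring B (C10–C9); no other ring is formed.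
- Acyclic enol acetate ⇐ key three-component union of an acylsilane, vinyllithium and (E)-4-bromo-3-methylbut-2-enyl pivalate: Brook rearrangement gives a siloxyallyl anion (ketone homoenolate) that forms C11–C12 and fixes the enol geometry.
- Acylsilane ⇐ acetyltrimethylsilane + geranyl bromide; allylic bromide ⇐ prenol.

Assumption: the acyl chain of the SMILES is read as 31 methylene carbons after the ester carbonyl (32-hydroxydotriacontanoate); the decalin is the ent-labdane series, (1S,4aR,8aR) in naphthalene numbering = (5R,9S,10R) in labdane numbering, which is used for atom labels below.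
Assumption: the (S)-configured binaphthol acid of step 6 is taken to give the (4aR,8aR) series, as the mirror image of the known pairing of the (R)-acid with the natural (5S,10S) series; if the sense proved opposite, the (R)-ligand would be used.

**Route**

Step 1
Reactants: 1 3-methylbut-2-en-1-ol (prenol)
Product: 2 3-methylbut-2-en-1-yl pivalate
Conditions: t-BuCOCl, pyridine, 4-(dimethylamino)pyridine (cat.), CH2Cl2, 0 °C → rt
Reagents that add atoms: pivaloyl chloride, CC(C)(C)C(Cl)=O
Why: Nucleophilic acyl substitution of a primary allylic alcohol; the pivalate resists the organolithium of step 5 and later deactivates the C13=C14 alkene toward acid.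

Step 2
Reactants: 2 3-methylbut-2-en-1-yl pivalate
Product: 3 (2E)-4-hydroxy-3-methylbut-2-en-1-yl pivalate
Conditions: SeO2 (0.3 equiv), t-BuOOH, CH2Cl2, rt
Reagents that add atoms: tert-butyl hydroperoxide, CC(C)(C)OO; selenium dioxide (oxygen carrier), O=[Se]=O
Why: Sharpless–Umbreit allylic oxidation (ene reaction, then [2,3]-sigmatropic shift) oxidises the (E)-methyl of the gem-dimethyl alkene, giving the (E)-allylic alcohol.

Step 3
Reactants: 3 (2E)-4-hydroxy-3-methylbut-2-en-1-yl pivalate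
Product: 4 (2E)-4-bromo-3-methylbut-2-en-1-yl pivalate
Conditions: CBr4, PPh3, CH2Cl2, 0 °C
Reagents that add atoms: carbon tetrabromide, BrC(Br)(Br)Br
Why: Appel bromination of the primary allylic alcohol under neutral conditions, without allylic transposition or loss of the E geometry.

Step 4
Reactants: 5 acetyltrimethylsilane; 6 geranyl bromide
Product: 8 (4E)-5,9-dimethyl-1-(trimethylsilyl)deca-4,8-dien-1-one, via lithium enolate 7 (not isolated)
Conditions: LiN(i-Pr)2, THF, −78 °C (5 added to the base); then 6, DMPU, −78 → −30 °C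
Reagents that add atoms: none
Why: Kinetic enolate alkylation (SN2) of the acylsilane at the primary allylic bromide; the E-alkene of the geranyl unit is untouched.

Step 5
Reactants: 8 (4E)-5,9-dimethyl-1-(trimethylsilyl)deca-4,8-dien-1-one; 4 (2E)-4-bromo-3-methylbut-2-en-1-yl pivalate
Product: 13 (2E,6Z,10E)-7-(acetyloxy)-3,11,15-trimethylhexadeca-2,6,10,14-tetraen-1-yl pivalate, via lithium alkoxide 9 (not isolated), via siloxyallyllithium 10 (not isolated), via silyl enol ether 11 (not isolated), via potassium enolate 12 (not isolated)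
Conditions: Bu3SnCH=CH2, n-BuLi, THF, −78 °C; 8, −78 → −45 °C; 4, −78 °C; KOt-Bu, −40 °C; Ac2O, −78 → 0 °C
Reagents that add atoms: vinyllithium, [Li]C=C (made in the flask from tributyl(vinyl)stannane, C=C[Sn](CCCC)(CCCC)CCCC, and n-BuLi); acetic anhydride, CC(=O)OC(C)=O
Why: Three-component acylsilane coupling through a 1,2-Brook rearrangement: vinyllithium adds to the acylsilane, alkoxide 9 rearranges to siloxyallyl anion 10 (a polarity-reversed ketone homoenolate), its γ-carbon C11 (the ketone β-carbon, normally electrophilic) is alkylated by the electrophilic allylic bromide carbon C12 to give the (Z)-silyl enol ether 11 (oxygen and new chain cis), and desilylation to enolate 12 followed by O-acetylation transfers that geometry to an acid-stable enol acetate.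

Step 6
Reactants: 13 (2E,6Z,10E)-7-(acetyloxy)-3,11,15-trimethylhexadeca-2,6,10,14-tetraen-1-yl pivalate
Product: 14 (2E)-3-methyl-5-[(1S,4aR,8aR)-5,5,8a-trimethyl-2-oxodecahydronaphthalen-1-yl]pent-2-en-1-yl pivalate
Conditions: SnCl4 (1.0 equiv), (S)-2′-[(2-fluorophenyl)methoxy]-1,1′-binaphthalen-2-ol (1.1 equiv), toluene, −78 °C, 2 d; aq NaHCO3; then 1,8-diazabicyclo[5.4.0]undec-7-ene (cat.), CH2Cl2, rt
Reagents that add atoms: none
Why: Proposed new method: the SnCl4-activated chiral phenol protonates the terminal isopropylidene on one enantioface and a chair–chair anti-addition cascade closes ring A (C4–C5, setting C5 and C10) and then ring B (C10–C9) onto the (Z)-enol acetate, whose geometry places the side chain equatorial at C9 (also the thermodynamic epimer after base), the acyloxycarbenium ion collapsing to the ketone while the pivalate keeps C13=C14 inert; the closest known reaction type is the Lewis-acid-assisted chiral Brønsted acid (binaphthol–SnCl4) polyene cyclization of homofarnesyl ethers and homo(polyprenyl)arenes, together with racemic enol-ester-terminated cation–olefin cyclizations.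

Step 7
Reactants: 14 (2E)-3-methyl-5-[(1S,4aR,8aR)-5,5,8a-trimethyl-2-oxodecahydronaphthalen-1-yl]pent-2-en-1-yl pivalate
Product: 15 (1S,4aR,8aR)-1-[(3E)-5-hydroxy-3-methylpent-3-en-1-yl]-5,5,8a-trimethyloctahydronaphthalen-2(1H)-one
Conditions: NaOMe (0.3 equiv), MeOH, 40 °C
Reagents that add atoms: none
Why: Base-catalysed transesterification removes the pivalate; C9, α to the ketone, stays in its favoured equatorial configuration.

Step 8
Reactants: 16 11-bromoundecan-1-ol
Product: 17 [(11-bromoundecyl)oxy](tert-butyl)dimethylsilane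
Conditions: TBSCl, imidazole, DMF, rt
Reagents that add atoms: tert-butyldimethylsilyl chloride, CC(C)(C)[Si](C)(C)Cl
Why: Standard silylation of a primary alcohol, needed for Grignard formation and for the later enolisation step.

Step 9
Reactants: 17 [(11-bromoundecyl)oxy](tert-butyl)dimethylsilane; 18 1,10-dibromodecane
Product: 20 [(21-bromohenicosyl)oxy](tert-butyl)dimethylsilane, via Grignard reagent 19 (not isolated)
Conditions: Mg, THF; then 18 (4 equiv), Li2CuCl4 (3 mol %), THF, −10 °C → rt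
Reagents that add atoms: none
Why: Kochi-type copper-catalysed sp3–sp3 Grignard cross-coupling; the excess of dibromide (recovered by distillation) suppresses double coupling.

Step 10
Reactants: 20 [(21-bromohenicosyl)oxy](tert-butyl)dimethylsilane; 21 11-bromoundecanoic acid
Product: 24 32-[(tert-butyldimethylsilyl)oxy]dotriacontanoic acid, via Grignard reagent 22 (not isolated), via chloromagnesium carboxylate 23 (not isolated)
Conditions: 20, Mg, THF, 45 °C; 21 + MeMgCl (1 equiv), THF, −20 °C; combine, Li2CuCl4 (3 mol %), −20 °C → rt; aq HCl to pH 3, 0 °C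
Reagents that add atoms: none
Why: Same Kochi-type copper-catalysed coupling, with the acid masked as its magnesium carboxylate; 21 + 10 methylenes plus the carboxyl carbon give the C32 chain.

Step 11
Reactants: 15 (1S,4aR,8aR)-1-[(3E)-5-hydroxy-3-methylpent-3-en-1-yl]-5,5,8a-trimethyloctahydronaphthalen-2(1H)-one; 24 32-[(tert-butyldimethylsilyl)oxy]dotriacontanoic acid
Product: 25 (2E)-3-methyl-5-[(1S,4aR,8aR)-5,5,8a-trimethyl-2-oxodecahydronaphthalen-1-yl]pent-2-en-1-yl 32-[(tert-butyldimethylsilyl)oxy]dotriacontanoate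
Conditions: N-(3-dimethylaminopropyl)-N′-ethylcarbodiimide hydrochloride, 4-(dimethylamino)pyridine, CH2Cl2, rt
Reagents that add atoms: none
Why: Steglich esterification of the only free hydroxyl (C15); no stereocentre is involved.

Step 12
Reactants: 25 (2E)-3-methyl-5-[(1S,4aR,8aR)-5,5,8a-trimethyl-2-oxodecahydronaphthalen-1-yl]pent-2-en-1-yl 32-[(tert-butyldimethylsilyl)oxy]dotriacontanoate
Product: 27 (2E)-3-methyl-5-[(1S,4aR,8aR)-5,5,8a-trimethyl-2-{[(trifluoromethyl)sulfonyl]oxy}-1,4,4a,5,6,7,8,8a-octahydronaphthalen-1-yl]pent-2-en-1-yl 32-[(tert-butyldimethylsilyl)oxy]dotriacontanoate, via lithium enolate 26 (not isolated)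
Conditions: LiN(SiMe3)2 (1.05 equiv), THF, −78 °C; PhNTf2, −78 → 0 °C
Reagents that add atoms: N-phenylbis(trifluoromethanesulfonimide), O=S(=O)(N(c1ccccc1)S(=O)(=O)C(F)(F)F)C(F)(F)F
Why: Kinetic deprotonation at the unhindered C7 methylene (the ketone is far more acidic than the ester α-CH2) and O-triflation give the Δ7 enol triflate regioselectively; C9 is not touched.

Step 13
Reactants: 27 (2E)-3-methyl-5-[(1S,4aR,8aR)-5,5,8a-trimethyl-2-{[(trifluoromethyl)sulfonyl]oxy}-1,4,4a,5,6,7,8,8a-octahydronaphthalen-1-yl]pent-2-en-1-yl 32-[(tert-butyldimethylsilyl)oxy]dotriacontanoate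
Product: 28 (2E)-5-[(1S,4aR,8aR)-2-(hydroxymethyl)-5,5,8a-trimethyl-1,4,4a,5,6,7,8,8a-octahydronaphthalen-1-yl]-3-methylpent-2-en-1-yl 32-[(tert-butyldimethylsilyl)oxy]dotriacontanoate
Conditions: Bu3SnCH2OH (1.5 equiv), Pd2(dba)3 (5 mol %), AsPh3 (20 mol %), LiCl (3 equiv), NMP, 50 °C
Reagents that add atoms: (tributylstannyl)methanol, OC[Sn](CCCC)(CCCC)CCCC
Why: Stille coupling with a hydroxymethyl anion equivalent makes C8–C17 from two carbons that are both carbonyl-type electrophiles in normal polarity; oxidative addition of zerovalent palladium to the enol triflate is expected to outpace ionisation of the primary allylic alkanoate under AsPh3 ligation.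

Step 14
Reactants: 28 (2E)-5-[(1S,4aR,8aR)-2-(hydroxymethyl)-5,5,8a-trimethyl-1,4,4a,5,6,7,8,8a-octahydronaphthalen-1-yl]-3-methylpent-2-en-1-yl 32-[(tert-butyldimethylsilyl)oxy]dotriacontanoate
Product: 29 (2E)-5-[(1S,4aR,8aR)-2-(hydroxymethyl)-5,5,8a-trimethyl-1,4,4a,5,6,7,8,8a-octahydronaphthalen-1-yl]-3-methylpent-2-en-1-yl 32-hydroxydotriacontanoate
Conditions: HF·pyridine, pyridine, THF, 0 °C → rt
Reagents that add atoms: none
Why: Fluoride-mediated cleavage of the primary silyl ether under buffered conditions that leave the allylic ester and allylic alcohol intact.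

**Compound list**

1 | 3-methylbut-2-en-1-ol | CC(C)=CCO | starting material
2 | 3-methylbut-2-en-1-yl pivalate | CC(C)=CCOC(=O)C(C)(C)C | intermediate
3 | (2E)-4-hydroxy-3-methylbut-2-en-1-yl pivalate | OC/C(C)=C/COC(=O)C(C)(C)C | intermediate
4 | (2E)-4-bromo-3-methylbut-2-en-1-yl pivalate | BrC/C(C)=C/COC(=O)C(C)(C)C | intermediate
5 | acetyltrimethylsilane | CC(=O)[Si](C)(C)C | starting material
6 | geranyl bromide, (2E)-1-bromo-3,7-dimethylocta-2,6-diene | CC(C)=CCC/C(C)=C/CBr | starting material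
7 | lithium 1-(trimethylsilyl)ethen-1-olate | [Li]OC(=C)[Si](C)(C)C | intermediate (not isolated)
8 | (4E)-5,9-dimethyl-1-(trimethylsilyl)deca-4,8-dien-1-one | CC(C)=CCC/C(C)=C/CCC(=O)[Si](C)(C)C | intermediate
9 | lithium (6E)-7,11-dimethyl-3-(trimethylsilyl)dodeca-1,6,10-trien-3-olate (racemic) | CC(C)=CCC/C(C)=C/CCC(O[Li])(C=C)[Si](C)(C)C | intermediate (not isolated)
10 | (2Z,6E)-7,11-dimethyl-3-[(trimethylsilyl)oxy]dodeca-2,6,10-trien-1-yllithium | CC(C)=CCC/C(C)=C/CC/C(O[Si](C)(C)C)=C/C[Li] | intermediate (not isolated)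
11 | (2E,6Z,10E)-3,11,15-trimethyl-7-[(trimethylsilyl)oxy]hexadeca-2,6,10,14-tetraen-1-yl pivalate | CC(C)=CCC/C(C)=C/CC/C(O[Si](C)(C)C)=C/CC/C(C)=C/COC(=O)C(C)(C)C | intermediate (not isolated)
12 | potassium (2E,6Z,10E)-3,11,15-trimethyl-1-(pivaloyloxy)hexadeca-2,6,10,14-tetraen-7-olate | CC(C)=CCC/C(C)=C/CC/C(O[K])=C/CC/C(C)=C/COC(=O)C(C)(C)C | intermediate (not isolated)
13 | (2E,6Z,10E)-7-(acetyloxy)-3,11,15-trimethylhexadeca-2,6,10,14-tetraen-1-yl pivalate | CC(C)=CCC/C(C)=C/CC/C(OC(C)=O)=C/CC/C(C)=C/COC(=O)C(C)(C)C | intermediate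
14 | (2E)-3-methyl-5-[(1S,4aR,8aR)-5,5,8a-trimethyl-2-oxodecahydronaphthalen-1-yl]pent-2-en-1-yl pivalate | C/C(=C\COC(=O)C(C)(C)C)CC[C@@H]1C(=O)CC[C@@H]2C(C)(C)CCC[C@@]12C | intermediate
15 | (1S,4aR,8aR)-1-[(3E)-5-hydroxy-3-methylpent-3-en-1-yl]-5,5,8a-trimethyloctahydronaphthalen-2(1H)-one | C/C(=C\CO)CC[C@@H]1C(=O)CC[C@@H]2C(C)(C)CCC[C@@]12C | intermediate
16 | 11-bromoundecan-1-ol | OCCCCCCCCCCCBr | starting material
17 | [(11-bromoundecyl)oxy](tert-butyl)dimethylsilane | BrCCCCCCCCCCCO[Si](C)(C)C(C)(C)C | intermediate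
18 | 1,10-dibromodecane | BrCCCCCCCCCCBr | starting material
19 | {11-[(tert-butyldimethylsilyl)oxy]undecyl}magnesium bromide | Br[Mg]CCCCCCCCCCCO[Si](C)(C)C(C)(C)C | intermediate (not isolated)
20 | [(21-bromohenicosyl)oxy](tert-butyl)dimethylsilane | BrCCCCCCCCCCCCCCCCCCCCCO[Si](C)(C)C(C)(C)C | intermediate
21 | 11-bromoundecanoic acid | OC(=O)CCCCCCCCCCBr | starting material
22 | {21-[(tert-butyldimethylsilyl)oxy]henicosyl}magnesium bromide | Br[Mg]CCCCCCCCCCCCCCCCCCCCCO[Si](C)(C)C(C)(C)C | intermediate (not isolated)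
23 | chloromagnesium 11-bromoundecanoate | Cl[Mg]OC(=O)CCCCCCCCCCBr | intermediate (not isolated)
24 | 32-[(tert-butyldimethylsilyl)oxy]dotriacontanoic acid | OC(=O)CCCCCCCCCCCCCCCCCCCCCCCCCCCCCCCO[Si](C)(C)C(C)(C)C | intermediate
25 | (2E)-3-methyl-5-[(1S,4aR,8aR)-5,5,8a-trimethyl-2-oxodecahydronaphthalen-1-yl]pent-2-en-1-yl 32-[(tert-butyldimethylsilyl)oxy]dotriacontanoate | C/C(=C\COC(=O)CCCCCCCCCCCCCCCCCCCCCCCCCCCCCCCO[Si](C)(C)C(C)(C)C)CC[C@@H]1C(=O)CC[C@@H]2C(C)(C)CCC[C@@]12C | intermediate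
26 | lithium Δ7-enolate of 25 (O–Li at C8, C7=C8) | C/C(=C\COC(=O)CCCCCCCCCCCCCCCCCCCCCCCCCCCCCCCO[Si](C)(C)C(C)(C)C)CC[C@@H]1C(O[Li])=CC[C@@H]2C(C)(C)CCC[C@@]12C | intermediate (not isolated)
27 | (2E)-3-methyl-5-[(1S,4aR,8aR)-5,5,8a-trimethyl-2-{[(trifluoromethyl)sulfonyl]oxy}-1,4,4a,5,6,7,8,8a-octahydronaphthalen-1-yl]pent-2-en-1-yl 32-[(tert-butyldimethylsilyl)oxy]dotriacontanoate | C/C(=C\COC(=O)CCCCCCCCCCCCCCCCCCCCCCCCCCCCCCCO[Si](C)(C)C(C)(C)C)CC[C@@H]1C(OS(=O)(=O)C(F)(F)F)=CC[C@@H]2C(C)(C)CCC[C@@]12C | intermediate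
28 | (2E)-5-[(1S,4aR,8aR)-2-(hydroxymethyl)-5,5,8a-trimethyl-1,4,4a,5,6,7,8,8a-octahydronaphthalen-1-yl]-3-methylpent-2-en-1-yl 32-[(tert-butyldimethylsilyl)oxy]dotriacontanoate | C/C(=C\COC(=O)CCCCCCCCCCCCCCCCCCCCCCCCCCCCCCCO[Si](C)(C)C(C)(C)C)CC[C@@H]1C(CO)=CC[C@@H]2C(C)(C)CCC[C@@]12C | intermediate
29 | (2E)-5-[(1S,4aR,8aR)-2-(hydroxymethyl)-5,5,8a-trimethyl-1,4,4a,5,6,7,8,8a-octahydronaphthalen-1-yl]-3-methylpent-2-en-1-yl 32-hydroxydotriacontanoate | C/C(=C\COC(=O)CCCCCCCCCCCCCCCCCCCCCCCCCCCCCCCO)CC[C@@H]1C(CO)=CC[C@@H]2C(C)(C)CCC[C@@]12C | target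

**Step count**
Total: 14 steps. Longest linear sequence: 10 steps (1, 2, 3, 5, 6, 7, 11, 12, 13, 14).

**Three steps most likely to fail**

Step 6 (enantioselective bicyclization; unprecedented terminator for this acid, and the enol acetate may be protonated in competition with the terminal alkene). Fallback, setting out from 13 and coming back at 14: give up asymmetric induction and resolve. Compound 13 is cyclized with SnCl4 alone (CH2Cl2, −78 °C, same work-up and base equilibration), which gives 14 together with its mirror image (2E)-3-methyl-5-[(1R,4aS,8aS)-5,5,8a-trimethyl-2-oxodecahydronaphthalen-1-yl]pent-2-en-1-yl pivalate F2. The two are separated by preparative supercritical-fluid chromatography on a cellulose tris(3,5-dimethylphenylcarbamate) phase, and 14 re-enters at step 7.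

Step 5 (one-flask Brook coupling; risks are α- versus γ-alkylation of the allyl anion, attack on the pivalate and loss of enol geometry on silyl-to-acetyl exchange). Fallback, setting out from 4 and 8 and coming back at 13: make the C11–C12 bond first and use the two-component Brook variant. Coupling of 4 with (E)-1,2-bis(tributylstannyl)ethene (Pd2(dba)3, AsPh3, THF, 50 °C) gives (2E,5E)-3-methyl-6-(tributylstannyl)hexa-2,5-dien-1-yl pivalate F1. Tin–lithium exchange (MeLi, THF, −100 °C) in the presence of 8, addition to the acylsilane, Brook rearrangement and γ-protonation (t-BuOH) then give silyl enol ether 11 without any allyl-anion alkylation. Compound 11 is converted into 13 as in step 5 (KOt-Bu; Ac2O).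

Step 13 (Stille hydroxymethylation; slow CH2OH transfer and possible ionisation of the allylic ester by palladium). Fallback, setting out from 15 and coming back at 28: install C17 before the ester, by a Shapiro reaction. Compound 15 is condensed with 2,4,6-tri(propan-2-yl)benzenesulfonohydrazide (MeOH, cat. HCl, rt) to the trisylhydrazone N′-[(1S,2E,4aR,8aR)-1-[(3E)-5-hydroxy-3-methylpent-3-en-1-yl]-5,5,8a-trimethyloctahydronaphthalen-2(1H)-ylidene]-2,4,6-tri(propan-2-yl)benzenesulfonohydrazide F3. Treatment with n-BuLi (3.3 equiv, THF, −78 → 0 °C) and then paraformaldehyde gives, through the C8 vinyllithium, the diol (2E)-5-[(1S,4aR,8aR)-2-(hydroxymethyl)-5,5,8a-trimethyl-1,4,4a,5,6,7,8,8a-octahydronaphthalen-1-yl]-3-methylpent-2-en-1-ol F4. Its less hindered C15 hydroxyl is esterified with 24 (carbodiimide, 4-(dimethylamino)pyridine, CH2Cl2, −20 °C) to give 28, which goes on to step 14.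

**Further compounds**

F1 | step 5 | (2E,5E)-3-methyl-6-(tributylstannyl)hexa-2,5-dien-1-yl pivalate | CCCC[Sn](CCCC)(CCCC)/C=C/C/C(C)=C/COC(=O)C(C)(C)C
F2 | step 6 | (2E)-3-methyl-5-[(1R,4aS,8aS)-5,5,8a-trimethyl-2-oxodecahydronaphthalen-1-yl]pent-2-en-1-yl pivalate | C/C(=C\COC(=O)C(C)(C)C)CC[C@H]1C(=O)CC[C@H]2C(C)(C)CCC[C@]12C
F3 | step 13 | N′-[(1S,2E,4aR,8aR)-1-[(3E)-5-hydroxy-3-methylpent-3-en-1-yl]-5,5,8a-trimethyloctahydronaphthalen-2(1H)-ylidene]-2,4,6-tri(propan-2-yl)benzenesulfonohydrazide | C/C(=C\CO)CC[C@@H]1/C(=N/NS(=O)(=O)c3c(C(C)C)cc(C(C)C)cc3C(C)C)CC[C@@H]2C(C)(C)CCC[C@@]12C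
F4 | step 13 | (2E)-5-[(1S,4aR,8aR)-2-(hydroxymethyl)-5,5,8a-trimethyl-1,4,4a,5,6,7,8,8a-octahydronaphthalen-1-yl]-3-methylpent-2-en-1-ol | C/C(=C\CO)CC[C@@H]1C(CO)=CC[C@@H]2C(C)(C)CCC[C@@]12C
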